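**Strategy.** Everything rests on a Diels–Alder disconnection of the cyclohexane into a vinyl ketone (ring CH–CH2 plus the future pyran carbons) and (Z)-1-bromo-2-silyloxybutadiene (ring CH2–CH2–C(Me)Cl–CHBr). The key step exploits that C(Me)Cl–CHBr of the carbocycle is a latent α-bromo ketone and that CHBr and the ring CH are cis-1,3. One cycloaddition forms the bond from the ring CH to the CH2 remote from bromine and the bond from CHBr to its neighbouring CH2, installs bromine, and sets both ring stereocentres (endo rule; face control by the α'-carbinol of the enone). Double methyl addition, stereoconvergent chlorination and a late selenoetherification–elimination complete the target.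

Key step: step 4

Remark: 12 and 13 are carried as epimer mixtures at the ring carbinol carbon (and 13 to 16 at the selenium-bearing carbon); the first converges in step 8 and the second is destroyed in step 10, so these centres are left open in the SMILES.

Step 1
Reactants: 1 ethyl glyoxylate; 2 3-methylbut-1-ene
Product: 3 ethyl (2R)-2-hydroxy-5-methylhex-4-enoate
Conditions: [Cu((R,R)-t-Bu-box)](SbF6)2 (10 mol%), CH2Cl2, 0 °C → rt, sealed tube
Reagents that add atoms: none
Why: Catalytic enantioselective carbonyl–ene reaction in which the chelated glyoxylate is attacked by the terminal CH2 of 2 while the allylic methine hydrogen is transferred, which gives the prenyl-type trisubstituted alkene, and the C2-symmetric ligand shields one aldehyde face so that the (R)-carbinol should form (the ligand antipode is chosen for this sense, the (S,S)-ligand of this catalyst family being expected to give (S)-hydroxy esters).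

Step 2
Reactants: 3 ethyl (2R)-2-hydroxy-5-methylhex-4-enoate
Product: 5 (4R)-4-hydroxy-7-methylocta-1,6-dien-3-one, via Weinreb amide 4 (not isolated)
Conditions: MeNHOMe·HCl, i-PrMgCl, THF, −20 °C; then CH2=CHMgBr, −20 → 0 °C; poured into cold 1 M HCl
Reagents that add atoms: vinylmagnesium bromide, C=C[Mg]Br
Why: Weinreb ketone synthesis in one flask, in which the ester is converted into the N-methoxy-N-methylamide while the hydroxyl is held as its magnesium alkoxide (which also protects the α-centre from enolisation), and the stable magnesium chelate formed with the vinyl Grignard reagent releases the enone only on acidic quench, so that over-addition and amine conjugate addition are avoided and no stereocentre is touched.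

Step 3
Reactants: 6 2-(trimethylsilyloxy)buta-1,3-diene
Product: 8 (1Z)-1-bromo-2-[(tert-butyldimethylsilyl)oxy]buta-1,3-diene, via 1-bromobut-3-en-2-one 7 (not isolated)
Conditions: NBS, CH2Cl2, −78 °C; then i-Pr2NEt, TBSOTf, −78 → 0 °C; used fresh
Reagents that add atoms: N-bromosuccinimide, O=C1CCC(=O)N1Br; tert-butyldimethylsilyl trifluoromethanesulfonate, CC(C)(C)[Si](C)(C)OS(=O)(=O)C(F)(F)F
Why: Electrophilic α-bromination of the silyl enol ether at its terminal carbon followed by soft enolisation and O-silylation of the α-bromo ketone toward the more acidic CH2Br position, which is expected to give the Z enol silane (bromine syn to oxygen), that is the diene with bromine in the outside position.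

Step 4
Reactants: 5 (4R)-4-hydroxy-7-methylocta-1,6-dien-3-one; 8 (1Z)-1-bromo-2-[(tert-butyldimethylsilyl)oxy]buta-1,3-diene
Product: 10 (2S,4S)-2-bromo-4-[(2R)-2-hydroxy-5-methylhex-4-enoyl]cyclohexan-1-one, via silyl enol ether cycloadduct 9 (not isolated)
Conditions: PhMe, BHT (cat.), 45 °C; then 1 M HCl, THF, 0 °C
Reagents that add atoms: none
Why: Thermal normal-demand Diels–Alder reaction through a concerted, suprafacial six-electron transition state: the silyloxy group at C2 makes the brominated terminus C1 the most nucleophilic diene carbon, so it bonds to the β-CH2 of the hydrogen-bond-activated enone while the diene CH2 terminus bonds to the α-carbon, the regiochemistry known for 2-silyloxybutadienes with vinyl ketones. The closest precedent is the cycloaddition of α'-hydroxy vinyl ketones, in which the internal O–H···O=C bond both activates the s-cis enone and fixes its conformation; the carbocycle is closed in the intermolecular [4+2] mode, and the enol ether left in the ring is hydrolysed on work-up to the ketone that later takes methyl and chlorine. The ring CH centre is controlled by the carbinol centre: the CH2–prenyl arm shields one face of the planar, hydrogen-bonded enone, the diene adds to the other, and the (R)-carbinol should therefore give the (S)-methine. The C–Br centre is controlled by the endo rule together with the Z geometry of 8 (bromine outside; any E isomer has bromine inside and should not react), which places bromine cis to the acyl group, the cis-1,3 relation of the target. The step needs regio-, endo- and facial selectivity, secured in turn by the silyloxy group, by secondary orbital overlap with the enone carbonyl and by the free hydroxyl; Lewis acids are left out so that the allylic bromide of 9 does not ionise.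

Step 5
Reactants: 10 (2S,4S)-2-bromo-4-[(2R)-2-hydroxy-5-methylhex-4-enoyl]cyclohexan-1-one
Product: 11 (2S,4S)-2-bromo-4-[(2R)-2-[(tert-butyldimethylsilyl)oxy]-5-methylhex-4-enoyl]cyclohexan-1-one
Conditions: TBSOTf, 2,6-lutidine, CH2Cl2, −78 °C
Reagents that add atoms: tert-butyldimethylsilyl trifluoromethanesulfonate, CC(C)(C)[Si](C)(C)OS(=O)(=O)C(F)(F)F
Why: O-Silylation of the secondary α-hydroxy ketone with a silyl triflate and a hindered pyridine base, which at −78 °C should outrun enol silylation of either ketone, the bulky non-chelating silyl ether being needed for the stereochemical course of step 6 and to block this oxygen in step 7.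

Step 6
Reactants: 11 (2S,4S)-2-bromo-4-[(2R)-2-[(tert-butyldimethylsilyl)oxy]-5-methylhex-4-enoyl]cyclohexan-1-one
Product: 12 (2S,4S)-2-bromo-4-[(2R,3R)-3-[(tert-butyldimethylsilyl)oxy]-2-hydroxy-6-methylhept-5-en-2-yl]-1-methylcyclohexan-1-ol (both C-1 epimers)
Conditions: MeLi, CeCl3 (MeCeCl2, excess), THF, −78 °C; aq. NH4Cl at −78 °C
Reagents that add atoms: methyllithium, [Li]C
Why: 1,2-Addition of a non-basic organocerium reagent to both ketones, the acyclic one under non-chelation (polar Felkin–Anh) control with the C–OSi bond anti to the incoming methyl, which should set the (R) tertiary carbinol next to the silyloxy centre, while the ring α-bromo ketone gives C-1 epimers that converge in step 8, and the low basicity of the reagent together with the cold quench should suppress enolisation and epoxide closure.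

Step 7
Reactants: 12 (2S,4S)-2-bromo-4-[(2R,3R)-3-[(tert-butyldimethylsilyl)oxy]-2-hydroxy-6-methylhept-5-en-2-yl]-1-methylcyclohexan-1-ol
Product: 13 (2S,4S)-2-bromo-4-[(2R,3R)-3-[(tert-butyldimethylsilyl)oxy]-2,6,6-trimethyl-5-(phenylselanyl)oxan-2-yl]-1-methylcyclohexan-1-ol
Conditions: PhSeCl, CH2Cl2, −78 °C → rt
Reagents that add atoms: benzeneselenenyl chloride, Cl[Se]c1ccccc1
Why: Phenylselenoetherification in which the seleniranium ion of the trisubstituted alkene is opened at its tertiary carbon (Markovnikov, 6-endo) by the tertiary hydroxyl, the HCl formed in the flask being expected to equilibrate any kinetic 5-exo tetrahydrofuran to the oxane, while the silyl ether blocks 5-endo closure by the secondary oxygen and the new C–Se centre is of no consequence because step 10 removes it.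

Step 8
Reactants: 13 (2S,4S)-2-bromo-4-[(2R,3R)-3-[(tert-butyldimethylsilyl)oxy]-2,6,6-trimethyl-5-(phenylselanyl)oxan-2-yl]-1-methylcyclohexan-1-ol
Product: 14 {[(2R,3R)-2-[(1S,3S,4S)-3-bromo-4-chloro-4-methylcyclohexyl]-2,6,6-trimethyl-5-(phenylselanyl)oxan-3-yl]oxy}(tert-butyl)dimethylsilane
Conditions: HCl (g), CH2Cl2, −20 → 0 °C
Reagents that add atoms: hydrogen chloride, Cl
Why: SN1 substitution of a tertiary alcohol with neighbouring-group participation, in which ionisation of either C-1 epimer gives the β-bromo tertiary cation that is bridged by the equatorial bromine on its own face, so that chloride should enter anti to bromine at the tertiary carbon and give the trans-diequatorial bromochloride with axial methyl, alkenes formed by E1 loss re-entering the same ion under excess HCl.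

Step 9
Reactants: 14 {[(2R,3R)-2-[(1S,3S,4S)-3-bromo-4-chloro-4-methylcyclohexyl]-2,6,6-trimethyl-5-(phenylselanyl)oxan-3-yl]oxy}(tert-butyl)dimethylsilane
Product: 15 (2R,3R)-2-[(1S,3S,4S)-3-bromo-4-chloro-4-methylcyclohexyl]-2,6,6-trimethyl-5-(phenylselanyl)oxan-3-ol
Conditions: 48% aq. HF, MeCN, rt
Reagents that add atoms: none
Why: Acidic fluoride cleavage of the silyl ether, chosen over basic fluoride to avoid E2 loss of the halides and carried out while the pyran is still the acid-stable saturated β-seleno oxane, with no stereocentre touched.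

Step 10
Reactants: 15 (2R,3R)-2-[(1S,3S,4S)-3-bromo-4-chloro-4-methylcyclohexyl]-2,6,6-trimethyl-5-(phenylselanyl)oxan-3-ol
Product: 17 (2R,3R)-2-[(1S,3S,4S)-3-bromo-4-chloro-4-methylcyclohexyl]-2,6,6-trimethyl-3,6-dihydro-2H-pyran-3-ol, via selenoxide 16 (not isolated)
Conditions: 30% H2O2, pyridine, THF, 0 °C → rt
Reagents that add atoms: none
Why: Selenide oxidation and syn-elimination of the selenoxide, regiospecific because the only β-hydrogens sit on C-4 of the oxane (C-6 is quaternary), so the alkene should form between C-4 and C-5 and give the allylic alcohol without touching any stereocentre.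

**Compound list**

1 | ethyl glyoxylate | CCOC(=O)C=O | starting material
2 | 3-methylbut-1-ene | CC(C)C=C | starting material
3 | ethyl (2R)-2-hydroxy-5-methylhex-4-enoate | CC(C)=CC[C@@H](O)C(=O)OCC | intermediate
4 | (2R)-2-hydroxy-N-methoxy-N,5-dimethylhex-4-enamide (not isolated) | CC(C)=CC[C@@H](O)C(=O)N(C)OC | intermediate
5 | (4R)-4-hydroxy-7-methylocta-1,6-dien-3-one | CC(C)=CC[C@@H](O)C(=O)C=C | intermediate
6 | 2-(trimethylsilyloxy)buta-1,3-diene | C=CC(=C)O[Si](C)(C)C | starting material
7 | 1-bromobut-3-en-2-one (not isolated) | BrCC(=O)C=C | intermediate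
8 | (1Z)-1-bromo-2-[(tert-butyldimethylsilyl)oxy]buta-1,3-diene | Br/C=C(/C=C)O[Si](C)(C)C(C)(C)C | intermediate
9 | (2R)-1-[(1S,5S)-5-bromo-4-[(tert-butyldimethylsilyl)oxy]cyclohex-3-en-1-yl]-2-hydroxy-5-methylhex-4-en-1-one (not isolated) | CC(C)=CC[C@@H](O)C(=O)[C@H]1CC=C(O[Si](C)(C)C(C)(C)C)[C@@H](Br)C1 | intermediate
10 | (2S,4S)-2-bromo-4-[(2R)-2-hydroxy-5-methylhex-4-enoyl]cyclohexan-1-one | CC(C)=CC[C@@H](O)C(=O)[C@H]1CCC(=O)[C@@H](Br)C1 | intermediate
11 | (2S,4S)-2-bromo-4-[(2R)-2-[(tert-butyldimethylsilyl)oxy]-5-methylhex-4-enoyl]cyclohexan-1-one | CC(C)=CC[C@@H](O[Si](C)(C)C(C)(C)C)C(=O)[C@H]1CCC(=O)[C@@H](Br)C1 | intermediate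
12 | (2S,4S)-2-bromo-4-[(2R,3R)-3-[(tert-butyldimethylsilyl)oxy]-2-hydroxy-6-methylhept-5-en-2-yl]-1-methylcyclohexan-1-ol (both C-1 epimers) | CC(C)=CC[C@@H](O[Si](C)(C)C(C)(C)C)[C@](C)(O)[C@H]1CCC(C)(O)[C@@H](Br)C1 | intermediate
13 | (2S,4S)-2-bromo-4-[(2R,3R)-3-[(tert-butyldimethylsilyl)oxy]-2,6,6-trimethyl-5-(phenylselanyl)oxan-2-yl]-1-methylcyclohexan-1-ol (epimers at C-1 and at oxane C-5) | CC1(C)C([Se]c2ccccc2)C[C@@H](O[Si](C)(C)C(C)(C)C)[C@@](C)([C@H]3CCC(C)(O)[C@@H](Br)C3)O1 | intermediate
14 | {[(2R,3R)-2-[(1S,3S,4S)-3-bromo-4-chloro-4-methylcyclohexyl]-2,6,6-trimethyl-5-(phenylselanyl)oxan-3-yl]oxy}(tert-butyl)dimethylsilane | CC1(C)C([Se]c2ccccc2)C[C@@H](O[Si](C)(C)C(C)(C)C)[C@@](C)([C@H]3CC[C@](C)(Cl)[C@@H](Br)C3)O1 | intermediate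
15 | (2R,3R)-2-[(1S,3S,4S)-3-bromo-4-chloro-4-methylcyclohexyl]-2,6,6-trimethyl-5-(phenylselanyl)oxan-3-ol | CC1(C)C([Se]c2ccccc2)C[C@@H](O)[C@@](C)([C@H]3CC[C@](C)(Cl)[C@@H](Br)C3)O1 | intermediate
16 | (2R,3R)-5-(benzeneseleninyl)-2-[(1S,3S,4S)-3-bromo-4-chloro-4-methylcyclohexyl]-2,6,6-trimethyloxan-3-ol (not isolated) | CC1(C)C([Se](=O)c2ccccc2)C[C@@H](O)[C@@](C)([C@H]3CC[C@](C)(Cl)[C@@H](Br)C3)O1 | intermediate
17 | (2R,3R)-2-[(1S,3S,4S)-3-bromo-4-chloro-4-methylcyclohexyl]-2,6,6-trimethyl-3,6-dihydro-2H-pyran-3-ol | CC1(C)C=C[C@@H](O)[C@@](C)([C@H]2CC[C@](C)(Cl)[C@@H](Br)C2)O1 | target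

**Step count.** Total: 10 steps. Longest linear sequence: 9 steps (1, 2, 4 to 10); step 3 is the one-step branch to the diene.

**Steps most likely to fail**

Step 4 (key step). The flexible CH2–prenyl arm may discriminate the enone faces poorly, endo selectivity may erode at 45 °C, or the brominated silyloxydiene may decompose before it reacts. Fallback: the ring is assembled from 5 and the robust parent diene 6 (toluene, 80 °C) to give the silyl enol ether (2R)-2-hydroxy-5-methyl-1-{4-[(trimethylsilyl)oxy]cyclohex-3-en-1-yl}hex-4-en-1-one F1. This is hydrolysed (1 M HCl, THF) to 4-[(2R)-2-hydroxy-5-methylhex-4-enoyl]cyclohexan-1-one F2, in which the ring carbon that bears the side chain is not stereogenic. Both ring centres are then set by a catalyst-controlled, desymmetrising enamine α-bromination (C2-symmetric 4,5-diphenylimidazolidine catalyst, 4,4-dibromo-2,6-di-tert-butylcyclohexa-2,5-dien-1-one, THF, −30 °C). The catalyst antipode is chosen to brominate the ring arm that leads to the 2S,4S product, and the C–Br centre can be equilibrated toward the cis isomer with acid. The sequence comes back to the route at 10.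

Step 7. Ring closure may go 5-exo (attack at the secondary alkene carbon), or the silyl ether may be lost so that the secondary oxygen closes instead. Fallback: the dihydropyran is made from 12 by a Wacker-type oxidative cyclisation (Pd(OAc)2 (10 mol%), pyridine, O2, toluene, 80 °C). Oxypalladation should place oxygen on the tertiary alkene carbon, and β-hydride elimination toward the ring CH2 should give (2S,4S)-2-bromo-4-[(2R,3R)-3-[(tert-butyldimethylsilyl)oxy]-2,6,6-trimethyl-3,6-dihydro-2H-pyran-2-yl]-1-methylcyclohexan-1-ol F3 directly. Its tertiary alcohol is converted to the chloride under neutral conditions with 1-chloro-N,N,2-trimethylprop-1-en-1-amine (CH2Cl2, 0 °C), again through the bromine-bridged cation, to give {[(2R,3R)-2-[(1S,3S,4S)-3-bromo-4-chloro-4-methylcyclohexyl]-2,6,6-trimethyl-3,6-dihydro-2H-pyran-3-yl]oxy}(tert-butyl)dimethylsilane F4. HF·pyridine (THF, 0 °C) then removes the silyl group and arrives at 17.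

Step 6. Metal chelation may erode the non-chelation selectivity at the acyclic ketone, or the α-bromo ketone may be lost by enolisation or halogen–metal exchange. Fallback: the two carbonyl groups are methylated separately. The crude cycloadduct 9 is not hydrolysed but O-silylated (TBSOTf, 2,6-lutidine, CH2Cl2, −78 °C) to give (2R)-1-[(1S,5S)-5-bromo-4-[(tert-butyldimethylsilyl)oxy]cyclohex-3-en-1-yl]-2-[(tert-butyldimethylsilyl)oxy]-5-methylhex-4-en-1-one F5, in which the ring ketone stays masked as its silyl enol ether. MeLi (THF, −78 °C) then adds only to the acyclic ketone to give (2R,3R)-2-[(1S,5S)-5-bromo-4-[(tert-butyldimethylsilyl)oxy]cyclohex-3-en-1-yl]-3-[(tert-butyldimethylsilyl)oxy]-6-methylhept-5-en-2-ol F6. Hydrolysis of the enol ether (1 M HCl, THF, 0 °C) gives (2S,4S)-2-bromo-4-[(2R,3R)-3-[(tert-butyldimethylsilyl)oxy]-2-hydroxy-6-methylhept-5-en-2-yl]cyclohexan-1-one F7. The non-basic MeTi(OiPr)3 (Et2O, 0 °C), which tolerates α-halo ketones and free hydroxyl groups, then adds to the ring ketone and comes back to the route at 12.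

Further compounds
F1 | step 4 | (2R)-2-hydroxy-5-methyl-1-{4-[(trimethylsilyl)oxy]cyclohex-3-en-1-yl}hex-4-en-1-one | CC(C)=CC[C@@H](O)C(=O)C1CCC(O[Si](C)(C)C)=CC1
F2 | step 4 | 4-[(2R)-2-hydroxy-5-methylhex-4-enoyl]cyclohexan-1-one | CC(C)=CC[C@@H](O)C(=O)C1CCC(=O)CC1
F3 | step 7 | (2S,4S)-2-bromo-4-[(2R,3R)-3-[(tert-butyldimethylsilyl)oxy]-2,6,6-trimethyl-3,6-dihydro-2H-pyran-2-yl]-1-methylcyclohexan-1-ol | CC1(C)C=C[C@@H](O[Si](C)(C)C(C)(C)C)[C@@](C)([C@H]2CCC(C)(O)[C@@H](Br)C2)O1
F4 | step 7 | {[(2R,3R)-2-[(1S,3S,4S)-3-bromo-4-chloro-4-methylcyclohexyl]-2,6,6-trimethyl-3,6-dihydro-2H-pyran-3-yl]oxy}(tert-butyl)dimethylsilane | CC1(C)C=C[C@@H](O[Si](C)(C)C(C)(C)C)[C@@](C)([C@H]2CC[C@](C)(Cl)[C@@H](Br)C2)O1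
F5 | step 6 | (2R)-1-[(1S,5S)-5-bromo-4-[(tert-butyldimethylsilyl)oxy]cyclohex-3-en-1-yl]-2-[(tert-butyldimethylsilyl)oxy]-5-methylhex-4-en-1-one | CC(C)=CC[C@@H](O[Si](C)(C)C(C)(C)C)C(=O)[C@H]1CC=C(O[Si](C)(C)C(C)(C)C)[C@@H](Br)C1
F6 | step 6 | (2R,3R)-2-[(1S,5S)-5-bromo-4-[(tert-butyldimethylsilyl)oxy]cyclohex-3-en-1-yl]-3-[(tert-butyldimethylsilyl)oxy]-6-methylhept-5-en-2-ol | CC(C)=CC[C@@H](O[Si](C)(C)C(C)(C)C)[C@](C)(O)[C@H]1CC=C(O[Si](C)(C)C(C)(C)C)[C@@H](Br)C1
F7 | step 6 | (2S,4S)-2-bromo-4-[(2R,3R)-3-[(tert-butyldimethylsilyl)oxy]-2-hydroxy-6-methylhept-5-en-2-yl]cyclohexan-1-one | CC(C)=CC[C@@H](O[Si](C)(C)C(C)(C)C)[C@](C)(O)[C@H]1CCC(=O)[C@@H](Br)C1
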